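**Assumption:** the small reagents and starting materials named are taken as commercial. Enolised polyketones are drawn as the tautomer used in the target SMILES, and stereodescriptors refer to that tautomer. A metal alkoxide that is only protonated on work-up is not counted as a separate compound.

## Retrosynthetic overview

1. The CH2–ring A bond is made last, by Michael addition of the enolised chiral acyl-trione (ring A) to an o-quinone methide released from the phenolic Mannich base of ring B.
2. Ring A is the only ring closed in the route. It comes from Dieckmann closure of an open-chain 3,5,7-triketo ester that already carries the quaternary stereocentre; that ester comes from an aldol between a quaternary β-keto ester and masked 3-oxohexanal.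
3. The quaternary stereocentre comes from two successive Fráter–Seebach alkylations (methyl, then prenyl) of methyl (R)-3-hydroxybutanoate, followed by oxidation of the controlling carbinol.
4. Ring B is bought as an aromatic ring (5-methoxyresorcinol) and dressed by two directed ortho-lithiations: aminomethylation between the two MOM ethers, then butanoylation.
5. Order: ring B is aromatic from the start, ring A is closed in step 9, and the two rings are joined in step 14.

## Route

**Step 1**
Reactants: 1 methyl (3R)-3-hydroxybutanoate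
Product: 3 methyl (2R,3R)-3-hydroxy-2-methylbutanoate, via dilithium alkoxide-enolate 2 (not isolated)
Conditions: LiN(iPr)2 (2.2 equiv), THF, −78 → −20 °C; MeI, DMPU, −78 → 0 °C; 1 M HCl
Reagents that add atoms: iodomethane, CI
Why: Fráter–Seebach alkylation, in which the chelated dilithium alkoxide-enolate is methylated on the face away from the C3 methyl group, giving the anti (2R,3R) product.

**Step 2**
Reactants: 3 methyl (2R,3R)-3-hydroxy-2-methylbutanoate
Product: 5 methyl (2R,3R)-3-hydroxy-2-methyl-2-(3-methylbut-2-en-1-yl)butanoate, via dilithium alkoxide-enolate 4 (not isolated)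
Conditions: LiN(iPr)2 (2.2 equiv), THF, −78 → −10 °C; prenyl bromide, DMPU, −78 → −20 °C; 1 M HCl
Reagents that add atoms: 1-bromo-3-methylbut-2-ene (prenyl bromide), CC(C)=CCBr
Why: second Fráter–Seebach alkylation, in which the re-formed chelated dianion takes the prenyl group on the same face as before, so the C3 carbinol sets the quaternary centre as 2R.

**Step 3**
Reactants: 5 methyl (2R,3R)-3-hydroxy-2-methyl-2-(3-methylbut-2-en-1-yl)butanoate
Product: 6 methyl (2R)-2-methyl-2-(3-methylbut-2-en-1-yl)-3-oxobutanoate
Conditions: Dess–Martin periodinane, CH2Cl2, 0 °C → rt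
Reagents that add atoms: none
Why: Dess–Martin oxidation removes the now unneeded carbinol centre, while the quaternary carbon has no α-hydrogen and cannot epimerise.

**Step 4**
Reactants: 7 ethyl 3-oxohexanoate
Product: 8 ethyl (2-propyl-1,3-dioxolan-2-yl)acetate
Conditions: HOCH2CH2OH, TsOH·H2O (cat.), toluene, reflux, Dean–Stark
Reagents that add atoms: ethane-1,2-diol, OCCO
Why: acid-catalysed ketalisation with azeotropic removal of water masks the ketone that will later become the butanoyl carbonyl.

**Step 5**
Reactants: 8 ethyl (2-propyl-1,3-dioxolan-2-yl)acetate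
Product: 9 (2-propyl-1,3-dioxolan-2-yl)acetaldehyde
Conditions: iBu2AlH (1.05 equiv), CH2Cl2, −78 °C; aq. KNaC4H4O6
Reagents that add atoms: none
Why: partial ester reduction, in which the tetrahedral aluminium hemiacetal survives at −78 °C and releases the aldehyde only on work-up.

**Step 6**
Reactants: 6 methyl (2R)-2-methyl-2-(3-methylbut-2-en-1-yl)-3-oxobutanoate; 9 (2-propyl-1,3-dioxolan-2-yl)acetaldehyde
Product: 11 methyl (2R,5RS)-5-hydroxy-2-methyl-2-(3-methylbut-2-en-1-yl)-3-oxo-6-(2-propyl-1,3-dioxolan-2-yl)hexanoate, via lithium enolate 10 (not isolated)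
Conditions: LiN(iPr)2 (1.05 equiv), THF, −78 °C; 9, −78 °C; AcOH
Reagents that add atoms: none
Why: directed aldol addition of a kinetic lithium enolate, where the acetyl CH3 is the only enolisable position of 6 and the new carbinol (a mixture) is oxidised away in the next step.

**Step 7**
Reactants: 11 methyl (2R,5RS)-5-hydroxy-2-methyl-2-(3-methylbut-2-en-1-yl)-3-oxo-6-(2-propyl-1,3-dioxolan-2-yl)hexanoate
Product: 12 methyl (2R)-2-methyl-2-(3-methylbut-2-en-1-yl)-3,5-dioxo-6-(2-propyl-1,3-dioxolan-2-yl)hexanoate
Conditions: Dess–Martin periodinane (1.1 equiv), pyridine, CH2Cl2, 0 °C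
Reagents that add atoms: none
Why: Dess–Martin oxidation of a β-hydroxy ketone to the β-diketone under buffered conditions that spare the ketal and the prenyl alkene.

**Step 8**
Reactants: 12 methyl (2R)-2-methyl-2-(3-methylbut-2-en-1-yl)-3,5-dioxo-6-(2-propyl-1,3-dioxolan-2-yl)hexanoate
Product: 13 methyl (2R)-2-methyl-2-(3-methylbut-2-en-1-yl)-3,5,7-trioxodecanoate
Conditions: 1 M aq. HCl, THF, rt, stopped at full conversion, used crude
Reagents that add atoms: water, O
Why: acid-catalysed ketal hydrolysis reveals the third ketone, kept mild and short so the triketone does not cyclodehydrate to a 4-pyranone.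

**Step 9**
Reactants: 13 methyl (2R)-2-methyl-2-(3-methylbut-2-en-1-yl)-3,5,7-trioxodecanoate
Product: 14 (4R)-2-butanoyl-3,5-dihydroxy-4-methyl-4-(3-methylbut-2-en-1-yl)cyclohexa-2,5-dien-1-one
Conditions: NaH (3 equiv), THF, 0 → 60 °C; 1 M HCl
Reagents that add atoms: none
Why: Dieckmann (intramolecular Claisen) condensation, in which C6 of the dianion acylates the ester in the only six-membered closure available, so the butanoyl group ends up next to the former ester carbon and the untouched quaternary centre becomes 4R.

**Step 10**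
Reactants: 15 5-methoxybenzene-1,3-diol
Product: 16 1-methoxy-3,5-bis(methoxymethoxy)benzene
Conditions: MOMCl (2.5 equiv), K2CO3, acetone, 0 °C → rt
Reagents that add atoms: chloromethyl methyl ether, COCCl
Why: Williamson-type O-alkylation protects both phenols as MOM ethers, which also serve as directing groups for lithiation.

**Step 11**
Reactants: 16 1-methoxy-3,5-bis(methoxymethoxy)benzene
Product: 18 1-[4-methoxy-2,6-bis(methoxymethoxy)phenyl]-N,N-dimethylmethanamine, via aryllithium 17 (not isolated)
Conditions: n-BuLi, TMEDA, THF, 0 °C; CH2=NMe2+ I−, −78 °C → rt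
Reagents that add atoms: N,N-dimethylmethyleneiminium iodide (Eschenmoser's salt), C=[N+](C)C.[I-]
Why: directed ortho-metalation at the carbon flanked by both MOM ethers, followed by Mannich-type capture of the aryllithium by the iminium ion, places the bridging carbon unambiguously between the two future hydroxyls.

**Step 12**
Reactants: 18 1-[4-methoxy-2,6-bis(methoxymethoxy)phenyl]-N,N-dimethylmethanamine
Product: 20 1-{3-[(dimethylamino)methyl]-6-methoxy-2,4-bis(methoxymethoxy)phenyl}butan-1-one, via aryllithium 19 (not isolated)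
Conditions: n-BuLi, TMEDA, THF, 0 °C; PrC(O)N(OMe)Me, −78 °C → rt; H2O
Reagents that add atoms: N-methoxy-N-methylbutanamide, CCCC(=O)N(C)OC
Why: second directed ortho-metalation at the only remaining type of ring C–H (between OMOM and OMe, two equivalent sites), followed by Weinreb ketone synthesis, which stops at the ketone.

**Step 13**
Reactants: 20 1-{3-[(dimethylamino)methyl]-6-methoxy-2,4-bis(methoxymethoxy)phenyl}butan-1-one
Product: 21 1-{3-[(dimethylamino)methyl]-2,4-dihydroxy-6-methoxyphenyl}butan-1-one
Conditions: HCl (3 M in MeOH), 40 °C; aq. NaHCO3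
Reagents that add atoms: none
Why: acid-catalysed acetal methanolysis removes both MOM groups while the benzylic amine is held as its stable ammonium salt.

**Step 14**
Reactants: 14 (4R)-2-butanoyl-3,5-dihydroxy-4-methyl-4-(3-methylbut-2-en-1-yl)cyclohexa-2,5-dien-1-one; 21 1-{3-[(dimethylamino)methyl]-2,4-dihydroxy-6-methoxyphenyl}butan-1-one
Product: 23 (4R)-2-butanoyl-6-[(3-butanoyl-2,6-dihydroxy-4-methoxyphenyl)methyl]-3,5-dihydroxy-4-methyl-4-(3-methylbut-2-en-1-yl)cyclohexa-2,5-dien-1-one, via o-quinone methide 22 (not isolated)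
Conditions: 14 (1.3 equiv), toluene, 100 °C, argon sweep
Reagents that add atoms: none
Why: thermal loss of dimethylamine from the phenolic Mannich base gives an o-quinone methide that undergoes Michael addition by the only free nucleophilic carbon of the acidic trione 14, creating no new stereocentre and leaving the quaternary centre untouched.

## Compound list

1 | methyl (3R)-3-hydroxybutanoate | COC(=O)C[C@@H](C)O | starting material
2 | dilithium alkoxide-enolate of 1 | [Li+].[Li+].COC([O-])=C[C@@H](C)[O-] | intermediate
3 | methyl (2R,3R)-3-hydroxy-2-methylbutanoate | COC(=O)[C@H](C)[C@@H](C)O | intermediate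
4 | dilithium alkoxide-enolate of 3 | [Li+].[Li+].COC([O-])=C(C)[C@@H](C)[O-] | intermediate
5 | methyl (2R,3R)-3-hydroxy-2-methyl-2-(3-methylbut-2-en-1-yl)butanoate | COC(=O)[C@](C)(CC=C(C)C)[C@@H](C)O | intermediate
6 | methyl (2R)-2-methyl-2-(3-methylbut-2-en-1-yl)-3-oxobutanoate | COC(=O)[C@](C)(CC=C(C)C)C(C)=O | intermediate
7 | ethyl 3-oxohexanoate | CCCC(=O)CC(=O)OCC | starting material
8 | ethyl (2-propyl-1,3-dioxolan-2-yl)acetate | CCCC1(CC(=O)OCC)OCCO1 | intermediate
9 | (2-propyl-1,3-dioxolan-2-yl)acetaldehyde | CCCC1(CC=O)OCCO1 | intermediate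
10 | lithium enolate of 6 (at the acetyl CH3) | [Li+].COC(=O)[C@](C)(CC=C(C)C)C([O-])=C | intermediate
11 | methyl (2R,5RS)-5-hydroxy-2-methyl-2-(3-methylbut-2-en-1-yl)-3-oxo-6-(2-propyl-1,3-dioxolan-2-yl)hexanoate | COC(=O)[C@](C)(CC=C(C)C)C(=O)CC(O)CC1(CCC)OCCO1 | intermediate
12 | methyl (2R)-2-methyl-2-(3-methylbut-2-en-1-yl)-3,5-dioxo-6-(2-propyl-1,3-dioxolan-2-yl)hexanoate | COC(=O)[C@](C)(CC=C(C)C)C(=O)CC(=O)CC1(CCC)OCCO1 | intermediate
13 | methyl (2R)-2-methyl-2-(3-methylbut-2-en-1-yl)-3,5,7-trioxodecanoate | COC(=O)[C@](C)(CC=C(C)C)C(=O)CC(=O)CC(=O)CCC | intermediate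
14 | (4R)-2-butanoyl-3,5-dihydroxy-4-methyl-4-(3-methylbut-2-en-1-yl)cyclohexa-2,5-dien-1-one | CCCC(=O)C1=C(O)[C@](C)(CC=C(C)C)C(O)=CC1=O | intermediate
15 | 5-methoxybenzene-1,3-diol (5-methoxyresorcinol) | COc1cc(O)cc(O)c1 | starting material
16 | 1-methoxy-3,5-bis(methoxymethoxy)benzene | COCOc1cc(OC)cc(OCOC)c1 | intermediate
17 | [4-methoxy-2,6-bis(methoxymethoxy)phenyl]lithium | [Li]c1c(OCOC)cc(OC)cc1OCOC | intermediate
18 | 1-[4-methoxy-2,6-bis(methoxymethoxy)phenyl]-N,N-dimethylmethanamine | COCOc1cc(OC)cc(OCOC)c1CN(C)C | intermediate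
19 | {3-[(dimethylamino)methyl]-6-methoxy-2,4-bis(methoxymethoxy)phenyl}lithium | [Li]c1c(OC)cc(OCOC)c(CN(C)C)c1OCOC | intermediate
20 | 1-{3-[(dimethylamino)methyl]-6-methoxy-2,4-bis(methoxymethoxy)phenyl}butan-1-one | CCCC(=O)c1c(OC)cc(OCOC)c(CN(C)C)c1OCOC | intermediate
21 | 1-{3-[(dimethylamino)methyl]-2,4-dihydroxy-6-methoxyphenyl}butan-1-one | CCCC(=O)c1c(OC)cc(O)c(CN(C)C)c1O | intermediate
22 | 4-butanoyl-5-hydroxy-3-methoxy-6-methylidenecyclohexa-2,4-dien-1-one | CCCC(=O)C1=C(O)C(=C)C(=O)C=C1OC | intermediate
23 | (4R)-2-butanoyl-6-[(3-butanoyl-2,6-dihydroxy-4-methoxyphenyl)methyl]-3,5-dihydroxy-4-methyl-4-(3-methylbut-2-en-1-yl)cyclohexa-2,5-dien-1-one | CCCC(=O)C1=C(O)[C@](C)(CC=C(C)C)C(O)=C(Cc2c(O)cc(OC)c(C(=O)CCC)c2O)C1=O | target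

## Step count and risks

Total steps: 14. Longest linear sequence: 8 steps (1, 2, 3, 6, 7, 8, 9, 14). The side branches are steps 4–5 (aldehyde 9) and steps 10–13 (Mannich base 21).

**Step 9 (Dieckmann closure onto an ester on a quaternary carbon).** The stabilised enolate of 13 may be too weak a nucleophile for the hindered ester, or 13 may be lost to pyranone formation first. The fallback sets out from ketal 12 and comes back at 14, bypassing 13. Treating 12 with LiN(iPr)2 (2.3 equiv, THF, −78 → 0 °C) gives the dilithium dienediolate of 12 F1, whose unstabilised terminal carbanion closes onto the ester in a kinetic Dieckmann reaction. This gives (4R)-3,5-dihydroxy-4-methyl-4-(3-methylbut-2-en-1-yl)-2-(2-propyl-1,3-dioxolan-2-yl)cyclohexa-2,5-dien-1-one F2. Hydrolysis of its dioxolane with 1 M HCl in THF then gives 14, so the butanoyl carbonyl is unmasked only after the ring exists.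

**Step 14 (thermal coupling).** Heating may cause self-condensation of the quinone methide, or the liberated dimethylamine may scramble the methylene bridge. The fallback sets out from 21 and comes back at 23. Quaternising 21 with MeI in acetone at rt gives [(3-butanoyl-2,6-dihydroxy-4-methoxyphenyl)methyl]trimethylammonium iodide F3. Adding this salt to the disodium salt of 14 (NaOMe, MeOH, 0 °C → rt) releases the same quinone methide 22 by loss of trimethylamine at or below room temperature, and Michael addition of the enolate gives 23 without heating and without a nucleophilic secondary amine present.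

**Step 11 (site of lithiation and heterogeneous iminium quench).** Some lithiation between OMOM and OMe, or a sluggish reaction of the hindered aryllithium with the insoluble iminium salt, would lower yield and purity. The fallback sets out from 16 and comes back at 18. Aryllithium 17 is trapped with DMF to give 4-methoxy-2,6-bis(methoxymethoxy)benzaldehyde F4, a symmetric crystalline aldehyde that can be freed of any regioisomer by recrystallisation. Reductive amination with Me2NH and NaBH(OAc)3 in 1,2-dichloroethane then gives 18.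

## Further compounds

F1 | step 9 | dilithium dienediolate (dianion) of 12 | [Li+].[Li+].COC(=O)[C@](C)(CC=C(C)C)C([O-])=CC([O-])=CC1(CCC)OCCO1
F2 | step 9 | (4R)-3,5-dihydroxy-4-methyl-4-(3-methylbut-2-en-1-yl)-2-(2-propyl-1,3-dioxolan-2-yl)cyclohexa-2,5-dien-1-one | CCCC1(OCCO1)C1=C(O)[C@](C)(CC=C(C)C)C(O)=CC1=O
F3 | step 14 | [(3-butanoyl-2,6-dihydroxy-4-methoxyphenyl)methyl]trimethylammonium iodide | CCCC(=O)c1c(OC)cc(O)c(C[N+](C)(C)C)c1O.[I-]
F4 | step 11 | 4-methoxy-2,6-bis(methoxymethoxy)benzaldehyde | COCOc1cc(OC)cc(OCOC)c1C=O
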